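**Plan**

Ring B is numbered B1 (prenyl), B2 (O-acyl), B3 (H), B4 and B5 (CH2OH), B6 (OH); ring A is the orsellinate ring.
Cuts, in retrosynthetic order: the B2 O–C(=O) ester bond to ring A; the bond from B5 to its CH2OH carbon, traced back to a lactone carbonyl brought in as CO2; the B1–prenyl bond.
Enabling feature: without the carbon on B5, ring B is a mirror-symmetric 2-prenylresorcinol with a single CH2OH at B4, so B3 and B5 are the same position and one carboxylation finishes the carbon skeleton.
Forward order: ring B is bought; prenyl is joined at B1; ortho-lithiation and CO2 close the only new ring (a phthalide lactone, later opened by hydride); its carbonyl tells the B2 and B6 oxygens apart; ring A is joined by esterification; one fluoride step unmasks everything.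
Stereochemistry: none to set. The target has no stereocentre and its only C=C carries two identical methyl groups.

Key step: step 6

Remark: the target is taken as drawn, with the ester on the ring-B oxygen next to the ring hydrogen and the free phenol next to a hydroxymethyl group.

**Route**

Step 1
Reactants: 1 methyl 3,5-dihydroxybenzoate
Product: 2 methyl 3,5-bis(methoxymethoxy)benzoate
Conditions: MOMCl (2.5 equiv), K2CO3, acetone, 0 °C to reflux
Reagents that add atoms: chloromethyl methyl ether (MOMCl), COCCl
Why: Williamson-type O-alkylation of both phenoxides installs the two MOM ethers, which later serve as ortho-directing groups; the methyl ester is inert to carbonate.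

Step 2
Reactants: 2 methyl 3,5-bis(methoxymethoxy)benzoate
Product: 3 [3,5-bis(methoxymethoxy)phenyl]methanol
Conditions: LiAlH4, THF, 0 °C
Reagents that add atoms: none
Why: Hydride reduction of a benzoate ester to the benzyl alcohol; MOM acetals do not react with LiAlH4.

Step 3
Reactants: 3 [3,5-bis(methoxymethoxy)phenyl]methanol
Product: 4 tert-butyl-[[3,5-bis(methoxymethoxy)phenyl]methoxy]dimethylsilane
Conditions: TBSCl, imidazole, DMF, rt
Reagents that add atoms: tert-butyldimethylsilyl chloride (TBSCl), CC(C)(C)[Si](C)(C)Cl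
Why: Imidazole-promoted silylation masks the hydroxyl, so the next lithiation is steered by the two MOM ethers alone and not by an alkoxide.

Step 4
Reactants: 4 tert-butyl-[[3,5-bis(methoxymethoxy)phenyl]methoxy]dimethylsilane; 5 prenyl bromide
Product: 8 tert-butyl-[[3,5-bis(methoxymethoxy)-4-(3-methylbut-2-enyl)phenyl]methoxy]dimethylsilane, via aryllithium 6 (not isolated), via arylcopper 7 (not isolated)
Conditions: n-BuLi, THF, 0 °C; CuBr·SMe2, −20 °C; 5, −20 °C to rt
Reagents that add atoms: prenyl bromide (compound 5), CC(C)=CCBr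
Why: Directed ortho-metalation removes the ring hydrogen flanked by both MOM ethers, and transmetalation to the arylcopper followed by allylic substitution at the primary carbon of prenyl bromide (copper-mediated aryl–allyl coupling) should give the linear prenyl arene.

Step 5
Reactants: 8 tert-butyl-[[3,5-bis(methoxymethoxy)-4-(3-methylbut-2-enyl)phenyl]methoxy]dimethylsilane
Product: 9 [3,5-bis(methoxymethoxy)-4-(3-methylbut-2-enyl)phenyl]methanol
Conditions: TBAF, THF, 0 °C to rt
Reagents that add atoms: none
Why: Fluoride-driven desilylation frees the benzylic alcohol that anchors the key lithiation; MOM ethers and the alkene are untouched.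

Step 6
Reactants: 9 [3,5-bis(methoxymethoxy)-4-(3-methylbut-2-enyl)phenyl]methanol; 10 carbon dioxide
Product: 13 5,7-bis(methoxymethoxy)-6-(3-methylbut-2-enyl)-3H-isobenzofuran-1-one, via ring-lithiated lithium alkoxide 11 (not isolated), via hydroxy acid 12 (not isolated)
Conditions: n-BuLi (2.4 equiv), TMEDA, Et2O, −20 to 0 °C; excess CO2, −78 °C to rt; 1 M aq. HCl to pH 2, rt
Reagents that add atoms: carbon dioxide (compound 10), O=C=O
Why: The first equivalent of n-BuLi gives the lithium alkoxide, and the second, coordinated to both the alkoxide oxygen and the neighbouring MOM ether, removes the ring hydrogen at B5 (directed ortho-metalation by complex-induced proximity); aryllithium 11 then adds to CO2 to form the B5–carboxyl bond. Acidification releases hydroxy acid 12, whose hydroxymethyl oxygen attacks the adjacent carboxyl carbon in a 5-exo-trig acyl substitution that closes the five-membered lactone. The closest known reaction type is the alkoxide- and alkoxy-directed ortho-lithiation of 3-alkoxybenzyl alcohols with CO2 trapping to give 7-alkoxyphthalides. No stereocentre is formed. Site selectivity is needed on two counts: between B3 and B5, which the mirror symmetry of 9 makes identical while B1 is blocked by prenyl, and between ring lithiation and deprotonation of the benzylic-allylic CH2 of the prenyl group, where the doubly coordinated ring position should be favoured kinetically at low temperature with an alkyllithium that is not a superbase. The new carbonyl lies peri to the B6 oxygen only, and this later distinguishes the two phenols.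

Step 7
Reactants: 13 5,7-bis(methoxymethoxy)-6-(3-methylbut-2-enyl)-3H-isobenzofuran-1-one
Product: 14 5,7-dihydroxy-6-(3-methylbut-2-enyl)-3H-isobenzofuran-1-one
Conditions: 3 M aq. HCl, MeOH, rt to 40 °C
Reagents that add atoms: none
Why: Acid-catalysed acetal exchange with methanol removes both MOM ethers; the five-membered lactone is the stable form under these conditions, and the mild temperature is chosen to keep the phenols from adding across the prenyl alkene.

Step 8
Reactants: 14 5,7-dihydroxy-6-(3-methylbut-2-enyl)-3H-isobenzofuran-1-one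
Product: 15 7-hydroxy-6-(3-methylbut-2-enyl)-5-prop-2-enoxy-3H-isobenzofuran-1-one
Conditions: allyl bromide (1.05 equiv), K2CO3 (1.1 equiv), acetone, rt
Reagents that add atoms: allyl bromide, C=CCBr
Why: Williamson etherification should take the C5 phenol (B2), which is para to the lactone carbonyl, more acidic and less hindered, while the C7 phenol (B6) is hydrogen-bonded to the peri carbonyl and flanked on both sides; the same selectivity is known for 6-alkyl-5,7-dihydroxyphthalides.

Step 9
Reactants: 15 7-hydroxy-6-(3-methylbut-2-enyl)-5-prop-2-enoxy-3H-isobenzofuran-1-one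
Product: 16 2,3-bis(hydroxymethyl)-6-(3-methylbut-2-enyl)-5-prop-2-enoxyphenol
Conditions: LiAlH4 (excess), THF, 0 °C to rt; aq. Rochelle salt work-up
Reagents that add atoms: none
Why: Hydride reduction of the lactone to the 1,2-bis(hydroxymethyl)arene after the phenol is converted to its aluminium phenoxide; the allyl ether and the alkene are inert, and the neutral work-up and low temperature protect the acid-labile ortho-hydroxybenzyl alcohol.

Step 10
Reactants: 16 2,3-bis(hydroxymethyl)-6-(3-methylbut-2-enyl)-5-prop-2-enoxyphenol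
Product: 17 tert-butyl-[2,3-bis[[tert-butyl(dimethyl)silyl]oxymethyl]-6-(3-methylbut-2-enyl)-5-prop-2-enoxyphenoxy]dimethylsilane
Conditions: TBSCl (4 equiv), imidazole, DMAP (cat.), DMF, rt to 40 °C
Reagents that add atoms: tert-butyldimethylsilyl chloride (TBSCl), CC(C)(C)[Si](C)(C)Cl
Why: Exhaustive silylation covers both primary alcohols and the hindered B6 phenol with one fluoride-labile group, so no acid is needed at the end of the synthesis.

Step 11
Reactants: 17 tert-butyl-[2,3-bis[[tert-butyl(dimethyl)silyl]oxymethyl]-6-(3-methylbut-2-enyl)-5-prop-2-enoxyphenoxy]dimethylsilane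
Product: 18 3-[tert-butyl(dimethyl)silyl]oxy-4,5-bis[[tert-butyl(dimethyl)silyl]oxymethyl]-2-(3-methylbut-2-enyl)phenol
Conditions: Pd(PPh3)4 (5 mol %), morpholine, THF, rt
Reagents that add atoms: none
Why: Tsuji–Trost deallylation: zerovalent palladium ionises the allyl aryl ether to a π-allyl complex that morpholine captures, freeing the B2 phenol; the prenyl group has no allylic leaving group and the silyl ethers are stable to the amine.

Step 12
Reactants: 19 orsellinic acid
Product: 20 tert-butyldimethylsilyl 2,4-bis[[tert-butyl(dimethyl)silyl]oxy]-6-methylbenzoate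
Conditions: TBSCl (3.5 equiv), imidazole, DMF, rt
Reagents that add atoms: tert-butyldimethylsilyl chloride (TBSCl), CC(C)(C)[Si](C)(C)Cl
Why: Silylation of both phenols and the carboxylic acid in one operation, as is standard for hydroxybenzoic acids.

Step 13
Reactants: 20 tert-butyldimethylsilyl 2,4-bis[[tert-butyl(dimethyl)silyl]oxy]-6-methylbenzoate
Product: 21 2,4-bis[[tert-butyl(dimethyl)silyl]oxy]-6-methylbenzoic acid
Conditions: AcOH–THF–H2O (3:1:1), rt
Reagents that add atoms: none
Why: Selective solvolysis of the silyl ester, which is far more labile than aryl silyl ethers under mild aqueous acid.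

Step 14
Reactants: 18 3-[tert-butyl(dimethyl)silyl]oxy-4,5-bis[[tert-butyl(dimethyl)silyl]oxymethyl]-2-(3-methylbut-2-enyl)phenol; 21 2,4-bis[[tert-butyl(dimethyl)silyl]oxy]-6-methylbenzoic acid
Product: 22 [3-[tert-butyl(dimethyl)silyl]oxy-4,5-bis[[tert-butyl(dimethyl)silyl]oxymethyl]-2-(3-methylbut-2-enyl)phenyl] 2,4-bis[[tert-butyl(dimethyl)silyl]oxy]-6-methylbenzoate
Conditions: DIC, DMAP (1 equiv), CH2Cl2, 0 °C to rt
Reagents that add atoms: none
Why: Steglich esterification: the carbodiimide activates the acid, DMAP relays the acyl group to the only free hydroxyl (the B2 phenol), as in depside couplings of protected orsellinic acids.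

Step 15
Reactants: 22 [3-[tert-butyl(dimethyl)silyl]oxy-4,5-bis[[tert-butyl(dimethyl)silyl]oxymethyl]-2-(3-methylbut-2-enyl)phenyl] 2,4-bis[[tert-butyl(dimethyl)silyl]oxy]-6-methylbenzoate
Product: 23 [3-hydroxy-4,5-bis(hydroxymethyl)-2-(3-methylbut-2-enyl)phenyl] 2,4-dihydroxy-6-methylbenzoate (target)
Conditions: TBAF (6 equiv), AcOH (6 equiv), THF, 0 °C to rt
Reagents that add atoms: none
Why: Fluoride-mediated cleavage of all five silyl ethers; the acetic acid buffer keeps phenoxides and alkoxides protonated, so the aryl ester, the ortho-hydroxybenzyl alcohol and the prenyl group should survive.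

**Compound list**

1 | methyl 3,5-dihydroxybenzoate | COC(=O)c1cc(O)cc(O)c1 | starting material
2 | methyl 3,5-bis(methoxymethoxy)benzoate | COCOc1cc(OCOC)cc(c1)C(=O)OC | intermediate
3 | [3,5-bis(methoxymethoxy)phenyl]methanol | COCOc1cc(CO)cc(OCOC)c1 | intermediate
4 | tert-butyl-[[3,5-bis(methoxymethoxy)phenyl]methoxy]dimethylsilane | COCOc1cc(CO[Si](C)(C)C(C)(C)C)cc(OCOC)c1 | intermediate
5 | prenyl bromide (1-bromo-3-methylbut-2-ene) | CC(C)=CCBr | starting material
6 | [4-[[tert-butyl(dimethyl)silyl]oxymethyl]-2,6-bis(methoxymethoxy)phenyl]lithium | [Li]c1c(OCOC)cc(CO[Si](C)(C)C(C)(C)C)cc1OCOC | intermediate (not isolated)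
7 | [4-[[tert-butyl(dimethyl)silyl]oxymethyl]-2,6-bis(methoxymethoxy)phenyl]copper | [Cu]c1c(OCOC)cc(CO[Si](C)(C)C(C)(C)C)cc1OCOC | intermediate (not isolated)
8 | tert-butyl-[[3,5-bis(methoxymethoxy)-4-(3-methylbut-2-enyl)phenyl]methoxy]dimethylsilane | CC(C)=CCc1c(OCOC)cc(CO[Si](C)(C)C(C)(C)C)cc1OCOC | intermediate
9 | [3,5-bis(methoxymethoxy)-4-(3-methylbut-2-enyl)phenyl]methanol | CC(C)=CCc1c(OCOC)cc(CO)cc1OCOC | intermediate
10 | carbon dioxide | O=C=O | starting material
11 | lithium [2-lithio-3,5-bis(methoxymethoxy)-4-(3-methylbut-2-enyl)phenyl]methanolate | [Li]OCc1cc(OCOC)c(CC=C(C)C)c(OCOC)c1[Li] | intermediate (not isolated)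
12 | 6-(hydroxymethyl)-2,4-bis(methoxymethoxy)-3-(3-methylbut-2-enyl)benzoic acid | CC(C)=CCc1c(OCOC)cc(CO)c(C(=O)O)c1OCOC | intermediate (not isolated)
13 | 5,7-bis(methoxymethoxy)-6-(3-methylbut-2-enyl)-3H-isobenzofuran-1-one | CC(C)=CCc1c(OCOC)cc2COC(=O)c2c1OCOC | intermediate
14 | 5,7-dihydroxy-6-(3-methylbut-2-enyl)-3H-isobenzofuran-1-one | CC(C)=CCc1c(O)cc2COC(=O)c2c1O | intermediate
15 | 7-hydroxy-6-(3-methylbut-2-enyl)-5-prop-2-enoxy-3H-isobenzofuran-1-one | C=CCOc1cc2COC(=O)c2c(O)c1CC=C(C)C | intermediate
16 | 2,3-bis(hydroxymethyl)-6-(3-methylbut-2-enyl)-5-prop-2-enoxyphenol | C=CCOc1cc(CO)c(CO)c(O)c1CC=C(C)C | intermediate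
17 | tert-butyl-[2,3-bis[[tert-butyl(dimethyl)silyl]oxymethyl]-6-(3-methylbut-2-enyl)-5-prop-2-enoxyphenoxy]dimethylsilane | C=CCOc1cc(CO[Si](C)(C)C(C)(C)C)c(CO[Si](C)(C)C(C)(C)C)c(O[Si](C)(C)C(C)(C)C)c1CC=C(C)C | intermediate
18 | 3-[tert-butyl(dimethyl)silyl]oxy-4,5-bis[[tert-butyl(dimethyl)silyl]oxymethyl]-2-(3-methylbut-2-enyl)phenol | CC(C)=CCc1c(O)cc(CO[Si](C)(C)C(C)(C)C)c(CO[Si](C)(C)C(C)(C)C)c1O[Si](C)(C)C(C)(C)C | intermediate
19 | orsellinic acid (2,4-dihydroxy-6-methylbenzoic acid) | Cc1cc(O)cc(O)c1C(=O)O | starting material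
20 | tert-butyldimethylsilyl 2,4-bis[[tert-butyl(dimethyl)silyl]oxy]-6-methylbenzoate | Cc1cc(O[Si](C)(C)C(C)(C)C)cc(O[Si](C)(C)C(C)(C)C)c1C(=O)O[Si](C)(C)C(C)(C)C | intermediate
21 | 2,4-bis[[tert-butyl(dimethyl)silyl]oxy]-6-methylbenzoic acid | Cc1cc(O[Si](C)(C)C(C)(C)C)cc(O[Si](C)(C)C(C)(C)C)c1C(=O)O | intermediate
22 | [3-[tert-butyl(dimethyl)silyl]oxy-4,5-bis[[tert-butyl(dimethyl)silyl]oxymethyl]-2-(3-methylbut-2-enyl)phenyl] 2,4-bis[[tert-butyl(dimethyl)silyl]oxy]-6-methylbenzoate | CC(C)=CCc1c(OC(=O)c2c(C)cc(O[Si](C)(C)C(C)(C)C)cc2O[Si](C)(C)C(C)(C)C)cc(CO[Si](C)(C)C(C)(C)C)c(CO[Si](C)(C)C(C)(C)C)c1O[Si](C)(C)C(C)(C)C | intermediate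
23 | [3-hydroxy-4,5-bis(hydroxymethyl)-2-(3-methylbut-2-enyl)phenyl] 2,4-dihydroxy-6-methylbenzoate | CC(C)=CCc1c(OC(=O)c2c(C)cc(O)cc2O)cc(CO)c(CO)c1O | target

**Step count**

Total: 15 steps. Longest linear sequence: 13 steps (steps 1–11, 14 and 15); steps 12 and 13 prepare the ring-A acid.

**Steps most likely to fail**

Step 6. Removal of the benzylic-allylic CH2 proton of the prenyl group, or an incomplete second lithiation of the alkoxide, could compete with ring metalation. The fallback fixes the metalation site with a halogen and sets out from 9. Ring bromination (NBS, MeCN, −20 °C; both open ring positions are equivalent and strongly activated) should give [2-bromo-3,5-bis(methoxymethoxy)-4-(3-methylbut-2-enyl)phenyl]methanol F1. n-BuLi (2.2 equiv, THF, −78 °C) then forms the alkoxide and exchanges bromine for lithium, giving the same dilithio species 11. Carboxylation and acidification as before bring the sequence back to the route at 13.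

Step 7. Under protic acid a phenol next to the prenyl group may add across the protonated alkene (dimethylchroman formation), or HCl or methanol may add to it, faster than the second acetal is cleaved. The fallback sets out from 13 and never exposes a free prenylresorcinol to protic acid. MgBr2·OEt2 (Et2O–CH2Cl2, rt) should cleave only the MOM ether peri to the lactone carbonyl by chelation, giving 7-hydroxy-5-(methoxymethoxy)-6-(3-methylbut-2-enyl)-3H-isobenzofuran-1-one F2. LiAlH4 reduction gives 2,3-bis(hydroxymethyl)-5-(methoxymethoxy)-6-(3-methylbut-2-enyl)phenol F3. Exhaustive silylation (TBSCl, imidazole, DMF) gives tert-butyl-[2,3-bis[[tert-butyl(dimethyl)silyl]oxymethyl]-5-(methoxymethoxy)-6-(3-methylbut-2-enyl)phenoxy]dimethylsilane F4. The remaining aryl MOM ether is then removed under non-protic conditions (TMSOTf, 2,2′-bipyridyl, CH2Cl2, 0 °C, then water), which should leave TBS ethers intact, and the sequence comes back to the route at 18.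

Step 14. Acyl transfer from the doubly ortho-substituted acid may be slow, so that rearrangement of the activated acid to the N-acylurea, or silyl migration from the ortho oxygen to the carboxylate, overtakes ester formation. The fallback sets out from 21 and replaces carbodiimide activation by a preformed acyl chloride and a phenoxide. 1-Chloro-N,N,2-trimethylprop-1-en-1-amine (CH2Cl2, 0 °C, neutral conditions) should give 2,4-bis[[tert-butyl(dimethyl)silyl]oxy]-6-methylbenzoyl chloride F5. This is added to the sodium phenoxide of 18 (NaH, THF, 0 °C), and the sequence comes back to the route at 22.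

**Further compounds**

F1 | step 6 | [2-bromo-3,5-bis(methoxymethoxy)-4-(3-methylbut-2-enyl)phenyl]methanol | CC(C)=CCc1c(OCOC)cc(CO)c(Br)c1OCOC
F2 | step 7 | 7-hydroxy-5-(methoxymethoxy)-6-(3-methylbut-2-enyl)-3H-isobenzofuran-1-one | CC(C)=CCc1c(OCOC)cc2COC(=O)c2c1O
F3 | step 7 | 2,3-bis(hydroxymethyl)-5-(methoxymethoxy)-6-(3-methylbut-2-enyl)phenol | CC(C)=CCc1c(OCOC)cc(CO)c(CO)c1O
F4 | step 7 | tert-butyl-[2,3-bis[[tert-butyl(dimethyl)silyl]oxymethyl]-5-(methoxymethoxy)-6-(3-methylbut-2-enyl)phenoxy]dimethylsilane | CC(C)=CCc1c(OCOC)cc(CO[Si](C)(C)C(C)(C)C)c(CO[Si](C)(C)C(C)(C)C)c1O[Si](C)(C)C(C)(C)C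
F5 | step 14 | 2,4-bis[[tert-butyl(dimethyl)silyl]oxy]-6-methylbenzoyl chloride | Cc1cc(O[Si](C)(C)C(C)(C)C)cc(O[Si](C)(C)C(C)(C)C)c1C(Cl)=O
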